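**Plan**
- Retrosynthesis: cut the eight O-protecting groups, then C2–C3 of flavanone ring C, then the O1–C2 ether, then the C5'–C6'' biaryl bond. This leaves luteolin, 3-bromo-4,5-dihydroxybenzaldehyde and 2',4'-dihydroxy-6'-methoxyacetophenone.
- Forward: luteolin (all three rings bought intact) is benzylated, iodinated at C6'' and joined to the ring-B boronate by Suzuki–Miyaura coupling. A Mitsunobu reaction with the ring-A phenol makes O1–C2, the acetyl group becomes a diazo ketone, and ring C closes last.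
- Enabling feature: the O1–CH2 methylene (future C2). Its C–H bonds are alpha to O1 and benzylic to ring B (para benzyloxy), and lie 1,6 to the diazo carbon (future C3) across C4–C4a–C8a–O1 of ring A. The 1,5 atom is O1 itself, so C–H insertion can only close the six-membered ring C.
- Polarity: C3 reacts as an electrophilic carbenoid instead of an enolate, and C2 as a hydridic C–H donor instead of a chalcone beta-carbon, so C2 needs no prior oxidation or leaving group.
- Stereochemistry: C2 (S), the only stereocentre, comes from catalyst-controlled choice between the two enantiotopic C2–H bonds. No basic step follows, so racemisation through the chalcone is avoided.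

Key step: step 11

Remark: the Rh2(PTTL)4 enantiomer that leads to 2S on this substrate is assigned from the sense of induction in the first run.
Remark: the target defines no axial configuration, so the C5'–C6'' axis is treated as not stereogenic in the free polyphenol; slowly interconverting rotamers of the benzylated intermediates would converge on deprotection.

Step 1
Reactants: 1 luteolin (2-(3,4-dihydroxyphenyl)-5,7-dihydroxy-4H-chromen-4-one)
Product: 2 7,3',4'-tri-O-benzylluteolin (7-(benzyloxy)-2-[3,4-bis(benzyloxy)phenyl]-5-hydroxy-4H-chromen-4-one)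
Conditions: BnBr (3.3 equiv), K2CO3, DMF, rt
Reagents that add atoms: benzyl bromide BrCc1ccccc1
Why: Williamson etherification; the 5-OH is hydrogen-bonded to the C4 carbonyl and much less nucleophilic, so only the 7-, 3'- and 4'-phenols should be alkylated.

Step 2
Reactants: 2 7,3',4'-tri-O-benzylluteolin
Product: 3 7,3',4'-tri-O-benzyl-6-iodoluteolin (7-(benzyloxy)-2-[3,4-bis(benzyloxy)phenyl]-5-hydroxy-6-iodo-4H-chromen-4-one)
Conditions: BnMe3N+ ICl2− (1.1 equiv), CaCO3, CH2Cl2/MeOH, rt
Reagents that add atoms: benzyltrimethylammonium dichloroiodate C[N+](C)(C)Cc1ccccc1.Cl[I-]Cl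
Why: electrophilic aromatic iodination; the free 5-OH makes the phloroglucinol ring the most electron-rich arene, and dichloroiodate is known to iodinate 5-hydroxy-7-alkoxyflavones at C6, ortho to the chelated phenol.

Step 3
Reactants: 3 7,3',4'-tri-O-benzyl-6-iodoluteolin
Product: 4 5,7,3',4'-tetra-O-benzyl-6-iodoluteolin (5,7-bis(benzyloxy)-2-[3,4-bis(benzyloxy)phenyl]-6-iodo-4H-chromen-4-one)
Conditions: BnBr (1.5 equiv), K2CO3, DMF, 70 °C
Reagents that add atoms: benzyl bromide BrCc1ccccc1
Why: Williamson etherification of the chelated phenol under forcing conditions; this removes the last acidic O–H, which would otherwise undergo O–H insertion in step 11.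

Step 4
Reactants: 5 3-bromo-4,5-dihydroxybenzaldehyde
Product: 6 3,4-bis(benzyloxy)-5-bromobenzaldehyde
Conditions: BnBr (2.3 equiv), K2CO3, DMF, 60 °C
Reagents that add atoms: benzyl bromide BrCc1ccccc1
Why: Williamson etherification of both catechol hydroxyls.

Step 5
Reactants: 6 3,4-bis(benzyloxy)-5-bromobenzaldehyde
Product: 7 [3,4-bis(benzyloxy)-5-bromophenyl]methanol
Conditions: NaBH4, MeOH/THF, 0 °C
Reagents that add atoms: none
Why: borohydride reduction of the aldehyde gives the benzylic carbon at the oxidation level needed for C2, before any flavone carbonyl is present.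

Step 6
Reactants: 7 [3,4-bis(benzyloxy)-5-bromophenyl]methanol
Product: 8 [3,4-bis(benzyloxy)-5-(4,4,5,5-tetramethyl-1,3,2-dioxaborolan-2-yl)phenyl]methanol
Conditions: B2pin2 (1.3 equiv), PdCl2(dppf) (5 mol %), KOAc, dioxane, 90 °C
Reagents that add atoms: bis(pinacolato)diboron CC1(C)OB(OC1(C)C)B1OC(C)(C)C(C)(C)O1
Why: Miyaura borylation; KOAc is too weak a base to trigger homocoupling and the free benzylic alcohol is tolerated.

Step 7
Reactants: 4 5,7,3',4'-tetra-O-benzyl-6-iodoluteolin; 8 the ring-B pinacol boronate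
Product: 9 biaryl benzylic alcohol (5,7-bis(benzyloxy)-6-[2,3-bis(benzyloxy)-5-(hydroxymethyl)phenyl]-2-[3,4-bis(benzyloxy)phenyl]-4H-chromen-4-one)
Conditions: Pd(OAc)2 (5 mol %), SPhos (10 mol %), K3PO4, toluene/H2O, 90 °C
Reagents that add atoms: none
Why: Suzuki–Miyaura coupling; the bulky biaryl dialkylphosphine supports oxidative addition and reductive elimination at the di-ortho-alkoxy iodide, so the tri-ortho-substituted C5'–C6'' bond should form while the flavone and the benzylic alcohol remain untouched.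

Step 8
Reactants: 10 1-(2,4-dihydroxy-6-methoxyphenyl)ethan-1-one
Product: 11 1-[4-(benzyloxy)-2-hydroxy-6-methoxyphenyl]ethan-1-one
Conditions: BnBr (1.05 equiv), K2CO3, acetone, reflux
Reagents that add atoms: benzyl bromide BrCc1ccccc1
Why: Williamson etherification selective for the 4-OH, because the 2-OH is hydrogen-bonded to the acetyl group; the methyl ether already in place will later be the ortho neighbour of the carbenoid that offers no activated C–H bond.

Step 9
Reactants: 9 biaryl benzylic alcohol; 11 1-[4-(benzyloxy)-2-hydroxy-6-methoxyphenyl]ethan-1-one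
Product: 12 aryl benzyl ether methyl ketone (1-[4-(benzyloxy)-2-methoxy-6-({3,4-bis(benzyloxy)-5-[5,7-bis(benzyloxy)-2-(3,4-bis(benzyloxy)phenyl)-4-oxo-4H-chromen-6-yl]benzyl}oxy)phenyl]ethan-1-one)
Conditions: PPh3, DIAD, THF, 0 °C to rt
Reagents that add atoms: none
Why: Mitsunobu etherification of the acidic ortho-acyl phenol with the primary benzylic alcohol makes the O1–C2 bond under neutral conditions, with no electron-rich benzylic halide to handle.

Step 10
Reactants: 12 aryl benzyl ether methyl ketone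
Product: 14 diazo ketone (2-diazo-1-[4-(benzyloxy)-2-methoxy-6-({3,4-bis(benzyloxy)-5-[5,7-bis(benzyloxy)-2-(3,4-bis(benzyloxy)phenyl)-4-oxo-4H-chromen-6-yl]benzyl}oxy)phenyl]ethan-1-one), via trifluoroacetyl ketone 13 (not isolated)
Conditions: LiN(SiMe3)2 (1.1 equiv), THF, −78 °C, then CF3CO2CH2CF3; 5 % aq. HCl work-up; then MsN3, Et3N, H2O (1 equiv), MeCN, rt
Reagents that add atoms: methanesulfonyl azide CS(=O)(=O)N=[N+]=[N-] (supplies the N2 of 14); 2,2,2-trifluoroethyl trifluoroacetate O=C(OCC(F)(F)F)C(F)(F)F (supplies the CF3CO group of 13 only)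
Why: detrifluoroacetylative diazo transfer (Claisen-type C-trifluoroacetylation of the kinetic lithium enolate, then Regitz-type transfer from the sulfonyl azide with loss of the trifluoroacetyl group); the methyl and benzyl ethers flanking the ketone cannot migrate to the enolate, and the flavone has no acidic C–H.

Step 11
Reactants: 14 diazo ketone
Product: 15 hepta-O-benzyl-5-O-methyl flavanone ((2S)-7-(benzyloxy)-2-{3,4-bis(benzyloxy)-5-[5,7-bis(benzyloxy)-2-(3,4-bis(benzyloxy)phenyl)-4-oxo-4H-chromen-6-yl]phenyl}-5-methoxychroman-4-one)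
Conditions: Rh2(PTTL)4 (dirhodium tetrakis[N-phthaloyl-tert-leucinate], 2 mol %; the enantiomer that delivers 2S), CH2Cl2, 4 Å MS, 0 °C, 14 added by syringe pump over 4 h
Reagents that add atoms: none
Why: The dirhodium carboxylate expels N2 from the terminal diazo ketone to give an electrophilic rhodium carbenoid at the future C3, which inserts into one C–H bond of the O1–CH2–aryl methylene through a concerted three-centre, hydride-transfer-like transition state, so that C3–C2 and C3–H form together and C3 ends as the CH2 of the flavanone. The closest known reaction types are the chiral dirhodium carboxylate-catalysed intramolecular C–H insertion of ortho-alkoxyaryl diazo ketones to chroman-4-ones and the Rh2(PTTL)4-catalysed insertion of aryldiazoacetates into ArO–CH2Ar bonds to give cis-2-aryl-2,3-dihydrobenzofurans. Ring C closes as a six-membered ring by 1,6-C–H insertion, and no five-membered C–H insertion can compete because the atom 1,5 to the carbenoid carbon is O1, which carries no hydrogen. C2 is the only new stereocentre and is set by the catalyst: insertion is stereoretentive at carbon, the phthalimido wall of the chosen enantiomer's chiral pocket should select the pro-S hydrogen of the enantiotopic pair, and its replacement by C3 gives 2S. The step needs chemoselectivity for C–H insertion over oxonium ylide formation at O1 (which would end in a [1,2]-benzyl Stevens shift) and over attack on the ortho methoxy group; this should be secured by the double activation of the C2–H bonds (alpha to O1 and benzylic to ring B with its para benzyloxy group), by the low basicity of O1, whose lone pair is delocalised into the acyl-bearing ring A, by the bulky carboxylate ligands, and by the methyl ether at the other ortho oxygen, which offers only strong primary C–H bonds. Slow addition at high dilution suppresses carbene dimerisation and intermolecular attack on the seven remote benzyl ethers.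

Step 12
Reactants: 15 hepta-O-benzyl-5-O-methyl flavanone
Product: 16 target ((2S)-2-{3,4-dihydroxy-5-[2-(3,4-dihydroxyphenyl)-5,7-dihydroxy-4-oxo-4H-chromen-6-yl]phenyl}-5,7-dihydroxychroman-4-one)
Conditions: BCl3 (1 M in CH2Cl2, excess), pentamethylbenzene (excess), CH2Cl2, −78 °C to 0 °C; MeOH quench, aqueous work-up
Reagents that add atoms: none
Why: Lewis acid ether cleavage with a cation scavenger; BCl3 ionises the seven aryl benzyl ethers at −78 °C while pentamethylbenzene traps each benzyl cation by Friedel–Crafts alkylation, the C5 methyl ether falls on warming through the C4=O–boron chelate, and the absence of base and the low temperature should leave the C2–O1 bond and the 2S centre intact.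

**Compound list**
1 | luteolin, 2-(3,4-dihydroxyphenyl)-5,7-dihydroxy-4H-chromen-4-one | O=c1cc(-c2ccc(O)c(O)c2)oc2cc(O)cc(O)c12 | starting material
2 | 7-(benzyloxy)-2-[3,4-bis(benzyloxy)phenyl]-5-hydroxy-4H-chromen-4-one | O=c1cc(-c2ccc(OCc3ccccc3)c(OCc3ccccc3)c2)oc2cc(OCc3ccccc3)cc(O)c12 | intermediate
3 | 7-(benzyloxy)-2-[3,4-bis(benzyloxy)phenyl]-5-hydroxy-6-iodo-4H-chromen-4-one | O=c1cc(-c2ccc(OCc3ccccc3)c(OCc3ccccc3)c2)oc2cc(OCc3ccccc3)c(I)c(O)c12 | intermediate
4 | 5,7-bis(benzyloxy)-2-[3,4-bis(benzyloxy)phenyl]-6-iodo-4H-chromen-4-one | O=c1cc(-c2ccc(OCc3ccccc3)c(OCc3ccccc3)c2)oc2cc(OCc3ccccc3)c(I)c(OCc3ccccc3)c12 | intermediate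
5 | 3-bromo-4,5-dihydroxybenzaldehyde | O=Cc1cc(O)c(O)c(Br)c1 | starting material
6 | 3,4-bis(benzyloxy)-5-bromobenzaldehyde | O=Cc1cc(OCc2ccccc2)c(OCc2ccccc2)c(Br)c1 | intermediate
7 | [3,4-bis(benzyloxy)-5-bromophenyl]methanol | OCc1cc(OCc2ccccc2)c(OCc2ccccc2)c(Br)c1 | intermediate
8 | [3,4-bis(benzyloxy)-5-(4,4,5,5-tetramethyl-1,3,2-dioxaborolan-2-yl)phenyl]methanol | OCc1cc(OCc2ccccc2)c(OCc2ccccc2)c(B2OC(C)(C)C(C)(C)O2)c1 | intermediate
9 | 5,7-bis(benzyloxy)-6-[2,3-bis(benzyloxy)-5-(hydroxymethyl)phenyl]-2-[3,4-bis(benzyloxy)phenyl]-4H-chromen-4-one | O=c1cc(-c2ccc(OCc3ccccc3)c(OCc3ccccc3)c2)oc2cc(OCc3ccccc3)c(-c3cc(CO)cc(OCc4ccccc4)c3OCc3ccccc3)c(OCc3ccccc3)c12 | intermediate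
10 | 1-(2,4-dihydroxy-6-methoxyphenyl)ethan-1-one | CC(=O)c1c(O)cc(O)cc1OC | starting material
11 | 1-[4-(benzyloxy)-2-hydroxy-6-methoxyphenyl]ethan-1-one | CC(=O)c1c(O)cc(OCc2ccccc2)cc1OC | intermediate
12 | 1-[4-(benzyloxy)-2-methoxy-6-({3,4-bis(benzyloxy)-5-[5,7-bis(benzyloxy)-2-(3,4-bis(benzyloxy)phenyl)-4-oxo-4H-chromen-6-yl]benzyl}oxy)phenyl]ethan-1-one | CC(=O)c1c(OCc2cc(OCc3ccccc3)c(OCc3ccccc3)c(-c3c(OCc4ccccc4)cc4oc(-c5ccc(OCc6ccccc6)c(OCc6ccccc6)c5)cc(=O)c4c3OCc3ccccc3)c2)cc(OCc2ccccc2)cc1OC | intermediate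
13 | 4,4,4-trifluoro-1-aryl-butane-1,3-dione, the C-trifluoroacetyl derivative of 12 | O=C(CC(=O)C(F)(F)F)c1c(OCc2cc(OCc3ccccc3)c(OCc3ccccc3)c(-c3c(OCc4ccccc4)cc4oc(-c5ccc(OCc6ccccc6)c(OCc6ccccc6)c5)cc(=O)c4c3OCc3ccccc3)c2)cc(OCc2ccccc2)cc1OC | intermediate (not isolated)
14 | 2-diazo-1-[4-(benzyloxy)-2-methoxy-6-({3,4-bis(benzyloxy)-5-[5,7-bis(benzyloxy)-2-(3,4-bis(benzyloxy)phenyl)-4-oxo-4H-chromen-6-yl]benzyl}oxy)phenyl]ethan-1-one | [N-]=[N+]=CC(=O)c1c(OCc2cc(OCc3ccccc3)c(OCc3ccccc3)c(-c3c(OCc4ccccc4)cc4oc(-c5ccc(OCc6ccccc6)c(OCc6ccccc6)c5)cc(=O)c4c3OCc3ccccc3)c2)cc(OCc2ccccc2)cc1OC | intermediate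
15 | (2S)-7-(benzyloxy)-2-{3,4-bis(benzyloxy)-5-[5,7-bis(benzyloxy)-2-(3,4-bis(benzyloxy)phenyl)-4-oxo-4H-chromen-6-yl]phenyl}-5-methoxychroman-4-one | O=C1C[C@@H](c2cc(OCc3ccccc3)c(OCc3ccccc3)c(-c3c(OCc4ccccc4)cc4oc(-c5ccc(OCc6ccccc6)c(OCc6ccccc6)c5)cc(=O)c4c3OCc3ccccc3)c2)Oc2cc(OCc3ccccc3)cc(OC)c21 | intermediate
16 | (2S)-2-{3,4-dihydroxy-5-[2-(3,4-dihydroxyphenyl)-5,7-dihydroxy-4-oxo-4H-chromen-6-yl]phenyl}-5,7-dihydroxychroman-4-one | O=C1C[C@@H](c2cc(O)c(O)c(-c3c(O)cc4oc(-c5ccc(O)c(O)c5)cc(=O)c4c3O)c2)Oc2cc(O)cc(O)c21 | target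

**Count**
Total steps: 12. Longest linear sequence: 8 steps (1, 2, 3, 7, 9, 10, 11, 12; the branch 4, 5, 6, 7, 9, 10, 11, 12 is equally long).

**Steps most likely to fail**

Step 11. The carbenoid may be captured by the lone pair of O1 (oxonium ylide, then [1,2]-benzyl shift) faster than it inserts into C2–H, or the catalyst may discriminate poorly between the two enantiotopic hydrogens. The fallback sets out from 9 and 11 and comes back at 15; it closes ring C at O1–C2 by known asymmetric oxa-Michael chemistry.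
- Alcohol 9 is oxidised with MnO2 in CH2Cl2 to the biaryl aldehyde F1.
- Ketone 11 is converted through its lithium dianion (LiN(SiMe3)2, THF, −78 °C, then di-tert-butyl dicarbonate) into the tert-butyl beta-keto ester F2.
- Knoevenagel condensation of F1 with F2 (piperidine, AcOH, toluene, 4 Å MS) should give the alkylidene beta-keto ester F3 as an E/Z mixture.
- A quinine- or quinidine-derived bifunctional thiourea (10 mol %, toluene, −25 °C; the pseudoenantiomer that gives 2S) should cyclise F3 by enantioselective intramolecular oxa-Michael addition to the 3-(tert-butoxycarbonyl)flavanone F4.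
- TsOH in toluene at 80 °C removes the tert-butyl ester with decarboxylation and gives 15.

Step 7. Protodeboronation of the ortho-alkoxy boronate may outrun transmetalation to the crowded di-ortho-benzyloxy arylpalladium iodide. The fallback sets out from 3 and 8 and comes back at 9. The coupling is moved one step earlier, onto the 5-hydroxy iodide 3, where the position next to iodine carries only a hydrogen-bonded OH instead of a benzyloxy group. The same Pd(OAc)2/SPhos/K3PO4 system should give the 5-hydroxy biaryl alcohol F5. Benzylation of its chelated phenol (BnBr, K2CO3, DMF, 70 °C; the benzylic alcohol is not alkylated by carbonate) gives 9.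

Step 12. Benzyl cations may escape the scavenger and C-benzylate the phloroglucinol rings, or ring C may ionise at C2–O1 under the Lewis acid and erode the configuration while seven benzyl ethers are still being cleaved. The fallback sets out from 15 and comes back at 16. The benzyl ethers are removed first without any cation, by hydrogenolysis (H2 1 atm, Pd(OH)2/C, THF/MeOH, rt, stopped before the flavone C2''=C3'' bond is reduced), to give the 5-O-methyl heptaphenol F6. The single peri methyl ether is then cleaved under chelation control with AlCl3 in MeCN at rt to give 16.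

**Further compounds**
F1 | step 11 | 3,4-bis(benzyloxy)-5-[5,7-bis(benzyloxy)-2-(3,4-bis(benzyloxy)phenyl)-4-oxo-4H-chromen-6-yl]benzaldehyde | O=Cc1cc(OCc2ccccc2)c(OCc2ccccc2)c(-c2c(OCc3ccccc3)cc3oc(-c4ccc(OCc5ccccc5)c(OCc5ccccc5)c4)cc(=O)c3c2OCc2ccccc2)c1
F2 | step 11 | tert-butyl 3-[4-(benzyloxy)-2-hydroxy-6-methoxyphenyl]-3-oxopropanoate | CC(C)(C)OC(=O)CC(=O)c1c(O)cc(OCc2ccccc2)cc1OC
F3 | step 11 | tert-butyl 2-[4-(benzyloxy)-2-hydroxy-6-methoxybenzoyl]-3-{3,4-bis(benzyloxy)-5-[5,7-bis(benzyloxy)-2-(3,4-bis(benzyloxy)phenyl)-4-oxo-4H-chromen-6-yl]phenyl}prop-2-enoate (E/Z mixture) | CC(C)(C)OC(=O)C(=Cc1cc(OCc2ccccc2)c(OCc2ccccc2)c(-c2c(OCc3ccccc3)cc3oc(-c4ccc(OCc5ccccc5)c(OCc5ccccc5)c4)cc(=O)c3c2OCc2ccccc2)c1)C(=O)c1c(O)cc(OCc2ccccc2)cc1OC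
F4 | step 11 | tert-butyl (2S)-7-(benzyloxy)-2-{3,4-bis(benzyloxy)-5-[5,7-bis(benzyloxy)-2-(3,4-bis(benzyloxy)phenyl)-4-oxo-4H-chromen-6-yl]phenyl}-5-methoxy-4-oxochromane-3-carboxylate (C3 epimerisable, keto/enol mixture) | O=C1C(C(=O)OC(C)(C)C)[C@@H](c2cc(OCc3ccccc3)c(OCc3ccccc3)c(-c3c(OCc4ccccc4)cc4oc(-c5ccc(OCc6ccccc6)c(OCc6ccccc6)c5)cc(=O)c4c3OCc3ccccc3)c2)Oc2cc(OCc3ccccc3)cc(OC)c21
F5 | step 7 | 7-(benzyloxy)-6-[2,3-bis(benzyloxy)-5-(hydroxymethyl)phenyl]-2-[3,4-bis(benzyloxy)phenyl]-5-hydroxy-4H-chromen-4-one | O=c1cc(-c2ccc(OCc3ccccc3)c(OCc3ccccc3)c2)oc2cc(OCc3ccccc3)c(-c3cc(CO)cc(OCc4ccccc4)c3OCc3ccccc3)c(O)c12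
F6 | step 12 | (2S)-2-{3,4-dihydroxy-5-[2-(3,4-dihydroxyphenyl)-5,7-dihydroxy-4-oxo-4H-chromen-6-yl]phenyl}-7-hydroxy-5-methoxychroman-4-one | O=C1C[C@@H](c2cc(O)c(O)c(-c3c(O)cc4oc(-c5ccc(O)c(O)c5)cc(=O)c4c3O)c2)Oc2cc(O)cc(OC)c21
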